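Begin with the Q readings.

| flask | Q | E | remark | time |
|---|---|---|---|---|
| alpha | 13 mM | 50 mM | run made earlier |  |
| epsilon | 30 mM | 50 mM | run made earlier |  |
| theta | 20 mM | 75 mM | run made earlier |  |
| flask | 20 mM | 50.0 mM |  | 40 h |

| run | time / h | Q / % | X / % | D / % |
|---|---|---|---|---|
| alpha | 6.00 | 66 | 12 | 15 |
| alpha | 15.0 | 44 | 21 | 29 |
| alpha | 30.0 | 23 | 24 | 32 |
| alpha | 50.0 | 11 | 25 | 28 |
| epsilon | 12.0 | 56 | 14 | 22 |
| epsilon | 25.0 | 37 | 18 | 29 |
| epsilon | 40.0 | 23 | 26 | 30 |
| epsilon | 50.0 | 21 | 18 | 35 |
| theta | 4.00 | 73 | 13 | 17 |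
| theta | 8.00 | 50 | 19 | 24 |
| theta | 20.0 | 24 | 27 | 34 |
| theta | 50.0 | 7 | 25 | 24 |

(readings scatter by 2 percentage points)

* Q at 40 h, in percent of the Q charged
* X at 40 h, in percent of the Q charged
* D at 40 h, in percent of the Q charged
* L at 40 h, in percent of the Q charged



Two of these readings look wrong together. In the alpha run, charged with 13 mM of Q, Q stands at 23% after 30.0 h, yet in the epsilon run, charged with 30 mM, it stands at the same 23% after 40.0 h. A pseudo-first-order fall, with [E] steady, gives the same percentage at the same time whatever the charge of Q, but here the time grew by a factor of 1.33 while the charge of Q grew by 2.31.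

So you should ask what the charge does to E. Q is 60.0% of the E charged in the epsilon run, more than the 26.0% in the alpha run. If E is used up along with Q, then at the same charge of E a larger charge of Q takes [E] further down and so slows the fall of Q.

Measure this slowing directly. The extra time to that reading per unit of the charged ratio [Q]/[E], the delay, read from these two scattered readings, is 29.4 h. The asked flask, with [E] at 50.0 mM like both runs and [Q] at 20 mM, should by this reckoning reach that percentage after 34.1 h. The theta run, with the same [Q] but [E] at 75 mM, stood near it sooner, at 20.0 h.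

Beyond that point, the alpha run's fall from 23% to 11% gives a late constant of 0.0369 h⁻¹. Over the remaining 5.88 h, that puts Q in the flask at 18.5% by my reckoning, with the scatter of the readings on it.

The forecast gave Q 20%, X 24%, D 31% and L 25%, holding that "Q decay is not clean first order".

The flask gives Q 19.7%, X 25.1%, D 32.6% and L 22.6%.

    Q + E ⇌ X (K = 65.0 M⁻¹, k = 1.31 × 10⁻⁴ M⁻¹ s⁻¹)
    Q + E → D (k = 2.08 × 10⁻⁴ M⁻¹ s⁻¹)
    E + X → L (k = 2.64 × 10⁻⁵ M⁻¹ s⁻¹)
    E + D → L (k = 1.50 × 10⁻⁴ M⁻¹ s⁻¹)

The delay put Q in this flask 1.2 percentage points below the result. Now use it on the neighbouring flask charged with 8.0 mM of Q, all else held. There the delay brings the reckoned time of 23% forward to 27.1 h. The same late constant then runs for 12.9 h and gives 14.3%. That neighbouring flask holds Q at 14.4% after 40.0 h, with E at 81.8% of its own charge.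

Readings and results come from a simulation for substances that don't exist.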